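**Retrosynthetic overview**

1. Feature used: C7 carries O and CH3 and lies between the C6 ketone and the C8 methylene, and C8 is bonded to C8a, the nucleophilic β-carbon of the ring A enol ether O2–C1=C8a (isochromene numbering). This is the retron of a 2-acyl-2-methyloxirane opened at its CH2 by that carbon.
2. Endgame: the orsellinate ring is built on the C7 oxygen (acylketene capture, aldol aromatisation). The allylic acetate comes from a C3 enoate kept as the tert-butyl ester until ring B exists, then taken through acid, mixed anhydride/NaBH4 and Ac2O, so that no aluminium hydride meets the C6 vinylogous carbonyl.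
3. Key disconnection C8–C8a: Lewis-acid opening of the keto epoxide of 4-ylidene-4H-pyran 13 by C8a closes ring B and frees the C7 carbinol.
4. 13 is cut at C4a=C5 into pyranthione 7 (from comanic acid 1) and epoxy diazoketone 11 (from (R)-2-methylglycidol 8, the only source of chirality), joined by a Rh2(OAc)4-mediated thione–diazoketone olefination.
5. Ring order: ring A is bought as the pyrone, ring B is closed in step 8, the benzenoid ring of the orsellinate is formed last (step 15).

Key step: step 8

Remark: the bicyclic core, and the atoms of 13 that become it, are numbered as in isochromene (C1, O2, C3, C4, C4a, C5 to C8, C8a). Compound 13 is expected as an interconverting pair of C4a=C5 isomers and is drawn as the isomer that cyclises.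

**Route**

Step 1
Reactants: 1 comanic acid (4-oxo-4H-pyran-2-carboxylic acid)
Product: 2 methyl 4-oxo-4H-pyran-2-carboxylate
Conditions: MeOH, H2SO4 (cat.), reflux
Reagents that add atoms: methanol, CO
Why: Fischer esterification of an acid-stable pyrone carboxylic acid.

Step 2
Reactants: 2 methyl 4-oxo-4H-pyran-2-carboxylate
Product: 3 2-(hydroxymethyl)-4H-pyran-4-one
Conditions: NaBH4, MeOH, −10 to 0 °C; AcOH quench
Reagents that add atoms: none
Why: Borohydride reduction of an activated ester (conjugated through C2=C3 to the pyrone carbonyl and flanked by the ring oxygen, as in chromone-2-carboxylates), while the pyrone carbonyl, a vinylogous ester, should be left alone at low temperature.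

Step 3
Reactants: 3 2-(hydroxymethyl)-4H-pyran-4-one; 4 tert-butyl (triphenylphosphoranylidene)acetate
Product: 6 tert-butyl (2E)-3-(4-oxo-4H-pyran-2-yl)prop-2-enoate, via 4-oxo-4H-pyran-2-carbaldehyde 5 (not isolated)
Conditions: MnO2 (activated, excess), 4 (1.3 equiv), CH2Cl2, rt
Reagents that add atoms: none
Why: Tandem MnO2 oxidation/Wittig olefination, in which the allylic-type alcohol is oxidised to the hydrate-prone aldehyde 5 and trapped at once by the stabilised ylide to give the (E)-enoate.

Step 4
Reactants: 6 tert-butyl (2E)-3-(4-oxo-4H-pyran-2-yl)prop-2-enoate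
Product: 7 tert-butyl (2E)-3-(4-thioxo-4H-pyran-2-yl)prop-2-enoate
Conditions: Lawesson's reagent (0.6 equiv), toluene, 80 °C
Reagents that add atoms: Lawesson's reagent, COc1ccc(cc1)P1(=S)SP(=S)(S1)c1ccc(OC)cc1
Why: Thionation with Lawesson's reagent, the strongly polarised pyrone carbonyl exchanging O for S far faster than the tert-butyl enoate.

Step 5
Reactants: 8 (R)-2-methylglycidol
Product: 9 (2S)-2-methyloxirane-2-carboxylic acid
Conditions: RuCl3·xH2O (cat.), NaIO4, MeCN/EtOAc/H2O, 0 °C to rt
Reagents that add atoms: sodium periodate, [Na+].[O-]I(=O)(=O)=O; water, O (together the source of the new carboxyl oxygen)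
Why: Sharpless RuCl3/NaIO4 oxidation of a primary alcohol to the acid, which epoxides tolerate; no bond to the stereocentre changes, and its descriptor becomes (S) only through the change in CIP priorities.

Step 6
Reactants: 9 (2S)-2-methyloxirane-2-carboxylic acid
Product: 11 2-diazo-1-[(2S)-2-methyloxiran-2-yl]ethan-1-one, via isobutyl carbonic mixed anhydride 10 (not isolated)
Conditions: i-BuOCOCl, N-methylmorpholine, THF, −20 °C; then CH2N2 (excess), Et2O, −20 to 0 °C
Reagents that add atoms: diazomethane, C=[N+]=[N-]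
Why: Arndt–Eistert-type acylation of diazomethane by a mixed carbonic anhydride, the standard neutral access to α,β-epoxy diazomethyl ketones, with excess diazomethane keeping the medium acid-free so that the epoxide survives.

Step 7
Reactants: 7 tert-butyl (2E)-3-(4-thioxo-4H-pyran-2-yl)prop-2-enoate; 11 2-diazo-1-[(2S)-2-methyloxiran-2-yl]ethan-1-one
Product: 13 tert-butyl (2E)-3-{(4E)-4-[2-((2S)-2-methyloxiran-2-yl)-2-oxoethylidene]-4H-pyran-2-yl}prop-2-enoate, via spiro-thiirane 12 (not isolated)
Conditions: Rh2(OAc)4 (2 mol %), toluene, 70 °C, slow addition of 11; then PPh3, 50 °C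
Reagents that add atoms: none
Why: Barton–Kellogg-type olefination in its rhodium-carbenoid version, as in thioamide–diazoketone couplings: the thione sulfur traps the carbenoid from 11 as a thiocarbonyl ylide that closes to thiirane 12, and PPh3, added once the diazo compound is consumed, removes sulfur to give the push–pull alkene.

Step 8
Reactants: 13 tert-butyl (2E)-3-{(4E)-4-[2-((2S)-2-methyloxiran-2-yl)-2-oxoethylidene]-4H-pyran-2-yl}prop-2-enoate
Product: 14 tert-butyl (2E)-3-[(7S)-7-hydroxy-7-methyl-6-oxo-7,8-dihydro-6H-isochromen-3-yl]prop-2-enoate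
Conditions: Sc(OTf)3 (20 mol %), 2,6-di-tert-butyl-4-methylpyridine (30 mol %), 4 Å MS, CH2Cl2, −20 °C to rt
Reagents that add atoms: none
Why: Proposed new method: Sc(OTf)3 on the epoxide oxygen, held there by chelation to the C6 carbonyl, polarises the C8–O bond, and C8a, the β-carbon of the ring A enol ether O2–C1=C8a, attacks the CH2 carbon in an SN2-like way; the C1 oxocarbenium ion then loses H8a to the hindered pyridine, which restores the chromophore and leaves the C7 alkoxide, the closest known reactions being Lewis-acid epoxy-arene and epoxide–enol ether cyclisations (Friedel–Crafts-type epoxide opening). Ring B (C8a, C4a, C5, C6, C7, C8) closes in the 6-endo-tet mode, because the 5-exo alternative would require attack at the fully substituted C7, whose cationic character is suppressed by the adjacent carbonyl. No stereocentre is formed, since no bond to C7 is made or broken, so the (S) centre brought in with 8 becomes the carbinol centre. The selectivity needed is C8a over C4, and the enoate on C3 should secure it by making C4 the electron-poor δ-carbon of a dienoate and by destabilising a cation at C3, while the two C4a=C5 isomers of 13 interconvert through the push–pull system so that all material can pass through the reactive one. A catalytic chelating trivalent scandium salt with a proton shuttle is chosen over stoichiometric BF3·OEt2 or a protic acid, because full complexation or C5 protonation of the vinylogous carbonyl would turn ring A into a pyrylium ion and switch off C8a, whereas in the chelate the metal passes to the new alkoxide as C8–O breaks.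

Step 9
Reactants: 14 tert-butyl (2E)-3-[(7S)-7-hydroxy-7-methyl-6-oxo-7,8-dihydro-6H-isochromen-3-yl]prop-2-enoate
Product: 15 (2E)-3-[(7S)-7-hydroxy-7-methyl-6-oxo-7,8-dihydro-6H-isochromen-3-yl]prop-2-enoic acid
Conditions: CF3CO2H/CH2Cl2 (1:4), 0 °C to rt
Reagents that add atoms: none
Why: Acidolysis of the tert-butyl ester with loss of isobutene; the tertiary α-ketol should not ionise because the cation would sit next to the carbonyl, and the chromophore is only protonated reversibly.

Step 10
Reactants: 15 (2E)-3-[(7S)-7-hydroxy-7-methyl-6-oxo-7,8-dihydro-6H-isochromen-3-yl]prop-2-enoic acid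
Product: 17 (7S)-7-hydroxy-3-[(1E)-3-hydroxyprop-1-en-1-yl]-7-methyl-7,8-dihydro-6H-isochromen-6-one, via isobutyl carbonic mixed anhydride 16 (not isolated)
Conditions: i-BuOCOCl, N-methylmorpholine, THF, −15 °C; then NaBH4, THF/MeOH, −15 to 0 °C
Reagents that add atoms: none
Why: Borohydride reduction of a mixed carbonic anhydride (1,2-selective for enoic acids) should be far faster than any attack on the C6 carbonyl, a doubly vinylogous ester, which avoids exposing the chromophore and its chelating α-ketol to an aluminium hydride.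

Step 11
Reactants: 17 (7S)-7-hydroxy-3-[(1E)-3-hydroxyprop-1-en-1-yl]-7-methyl-7,8-dihydro-6H-isochromen-6-one
Product: 18 (2E)-3-[(7S)-7-hydroxy-7-methyl-6-oxo-7,8-dihydro-6H-isochromen-3-yl]prop-2-en-1-yl acetate
Conditions: Ac2O, pyridine, CH2Cl2, 0 °C
Reagents that add atoms: acetic anhydride, CC(=O)OC(C)=O
Why: Acetylation with Ac2O/pyridine without an acyl-transfer catalyst is selective for the primary allylic alcohol over the hindered tertiary α-ketol.

Step 12
Reactants: 19 2,2,6-trimethyl-4H-1,3-dioxin-4-one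
Product: 20 2,2-dimethyl-6-(2-oxopropyl)-4H-1,3-dioxin-4-one
Conditions: LiN(SiMe3)2 (2 equiv), THF, −78 °C; AcCl; aq. HCl quench
Reagents that add atoms: acetyl chloride, CC(Cl)=O
Why: Claisen-type γ-C-acylation of the lithium dienolate of the dioxinone, the second equivalent of base taking up the more acidic product.

Step 13
Reactants: 20 2,2-dimethyl-6-(2-oxopropyl)-4H-1,3-dioxin-4-one
Product: 21 6-(2,4-dioxopentyl)-2,2-dimethyl-4H-1,3-dioxin-4-one
Conditions: LiN(i-Pr)2 (2.2 equiv), THF, −78 °C; MeC(O)N(OMe)Me, −78 to −40 °C; aq. HCl quench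
Reagents that add atoms: N-methoxy-N-methylacetamide, CC(=O)N(C)OC
Why: Terminal C-acylation of the dianion of the β-keto dioxinone by a Weinreb amide (Weiler-type dianion chemistry), the chelated tetrahedral intermediate preventing over-addition.

Step 14
Reactants: 18 (2E)-3-[(7S)-7-hydroxy-7-methyl-6-oxo-7,8-dihydro-6H-isochromen-3-yl]prop-2-en-1-yl acetate; 21 6-(2,4-dioxopentyl)-2,2-dimethyl-4H-1,3-dioxin-4-one
Product: 23 (7S)-3-[(1E)-3-acetoxyprop-1-en-1-yl]-7-methyl-6-oxo-7,8-dihydro-6H-isochromen-7-yl 3,5,7-trioxooctanoate, via acylketene 22 (not isolated)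
Conditions: 21 (1.5 equiv), toluene, 110 °C, 4 Å MS; taken on without chromatography
Reagents that add atoms: none
Why: Thermal retro-[4+2] of the dioxinone releases acetone and acylketene 22, a small and highly electrophilic acylating agent that the tertiary C7 alcohol should capture (acylketene esterification) without any bond to C7 being touched.

Step 15
Reactants: 23 (7S)-3-[(1E)-3-acetoxyprop-1-en-1-yl]-7-methyl-6-oxo-7,8-dihydro-6H-isochromen-7-yl 3,5,7-trioxooctanoate
Product: 25 (7S)-3-[(1E)-3-acetoxyprop-1-en-1-yl]-7-methyl-6-oxo-7,8-dihydro-6H-isochromen-7-yl 2,4-dihydroxy-6-methylbenzoate, via aldol adduct 24 (not isolated)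
Conditions: Et3N, CH2Cl2, 0 °C to rt; then AcOH
Reagents that add atoms: none
Why: Biomimetic aldol aromatisation, in which the carbon between the ester and the first ketone of the chain adds to the terminal methyl ketone and adduct 24 dehydrates and enolises to the resorcylate, under conditions mild enough for the allylic acetate and the C7 ester.

**Compound list**

1 | comanic acid (4-oxo-4H-pyran-2-carboxylic acid) | O=C(O)C1=CC(=O)C=CO1 | starting material
2 | methyl 4-oxo-4H-pyran-2-carboxylate | COC(=O)C1=CC(=O)C=CO1 | intermediate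
3 | 2-(hydroxymethyl)-4H-pyran-4-one | OCC1=CC(=O)C=CO1 | intermediate
4 | tert-butyl (triphenylphosphoranylidene)acetate | CC(C)(C)OC(=O)C=P(c1ccccc1)(c1ccccc1)c1ccccc1 | starting material
5 | 4-oxo-4H-pyran-2-carbaldehyde (formed in the flask) | O=CC1=CC(=O)C=CO1 | intermediate
6 | tert-butyl (2E)-3-(4-oxo-4H-pyran-2-yl)prop-2-enoate | CC(C)(C)OC(=O)/C=C/C1=CC(=O)C=CO1 | intermediate
7 | tert-butyl (2E)-3-(4-thioxo-4H-pyran-2-yl)prop-2-enoate | CC(C)(C)OC(=O)/C=C/C1=CC(=S)C=CO1 | intermediate
8 | (R)-2-methylglycidol, [(2R)-2-methyloxiran-2-yl]methanol | OC[C@]1(C)CO1 | starting material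
9 | (2S)-2-methyloxirane-2-carboxylic acid | OC(=O)[C@]1(C)CO1 | intermediate
10 | isobutyl carbonic (2S)-2-methyloxirane-2-carboxylic anhydride (formed in the flask) | CC(C)COC(=O)OC(=O)[C@]1(C)CO1 | intermediate
11 | 2-diazo-1-[(2S)-2-methyloxiran-2-yl]ethan-1-one | [N-]=[N+]=CC(=O)[C@]1(C)CO1 | intermediate
12 | tert-butyl (2E)-3-{2-[(2S)-2-methyloxirane-2-carbonyl]-6-oxa-1-thiaspiro[2.5]octa-4,7-dien-5-yl}prop-2-enoate (spiro-thiirane, thiirane carbons unassigned, formed in the flask) | CC(C)(C)OC(=O)/C=C/C1=CC2(SC2C(=O)[C@]3(C)CO3)C=CO1 | intermediate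
13 | tert-butyl (2E)-3-{(4E)-4-[2-((2S)-2-methyloxiran-2-yl)-2-oxoethylidene]-4H-pyran-2-yl}prop-2-enoate | CC(C)(C)OC(=O)/C=C/C1=C/C(=C/C(=O)[C@]2(C)CO2)C=CO1 | intermediate
14 | tert-butyl (2E)-3-[(7S)-7-hydroxy-7-methyl-6-oxo-7,8-dihydro-6H-isochromen-3-yl]prop-2-enoate | CC(C)(C)OC(=O)/C=C/C1=CC2=CC(=O)[C@@](C)(O)CC2=CO1 | intermediate
15 | (2E)-3-[(7S)-7-hydroxy-7-methyl-6-oxo-7,8-dihydro-6H-isochromen-3-yl]prop-2-enoic acid | OC(=O)/C=C/C1=CC2=CC(=O)[C@@](C)(O)CC2=CO1 | intermediate
16 | isobutyl carbonic (2E)-3-[(7S)-7-hydroxy-7-methyl-6-oxo-7,8-dihydro-6H-isochromen-3-yl]prop-2-enoic anhydride (formed in the flask) | CC(C)COC(=O)OC(=O)/C=C/C1=CC2=CC(=O)[C@@](C)(O)CC2=CO1 | intermediate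
17 | (7S)-7-hydroxy-3-[(1E)-3-hydroxyprop-1-en-1-yl]-7-methyl-7,8-dihydro-6H-isochromen-6-one | OC/C=C/C1=CC2=CC(=O)[C@@](C)(O)CC2=CO1 | intermediate
18 | (2E)-3-[(7S)-7-hydroxy-7-methyl-6-oxo-7,8-dihydro-6H-isochromen-3-yl]prop-2-en-1-yl acetate | CC(=O)OC/C=C/C1=CC2=CC(=O)[C@@](C)(O)CC2=CO1 | intermediate
19 | 2,2,6-trimethyl-4H-1,3-dioxin-4-one | CC1=CC(=O)OC(C)(C)O1 | starting material
20 | 2,2-dimethyl-6-(2-oxopropyl)-4H-1,3-dioxin-4-one | CC(=O)CC1=CC(=O)OC(C)(C)O1 | intermediate
21 | 6-(2,4-dioxopentyl)-2,2-dimethyl-4H-1,3-dioxin-4-one | CC(=O)CC(=O)CC1=CC(=O)OC(C)(C)O1 | intermediate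
22 | 3,5,7-trioxooct-1-en-1-one (acylketene, formed in the flask) | CC(=O)CC(=O)CC(=O)C=C=O | intermediate
23 | (7S)-3-[(1E)-3-acetoxyprop-1-en-1-yl]-7-methyl-6-oxo-7,8-dihydro-6H-isochromen-7-yl 3,5,7-trioxooctanoate | CC(=O)OC/C=C/C1=CC2=CC(=O)[C@@](C)(OC(=O)CC(=O)CC(=O)CC(=O)C)CC2=CO1 | intermediate
24 | (7S)-3-[(1E)-3-acetoxyprop-1-en-1-yl]-7-methyl-6-oxo-7,8-dihydro-6H-isochromen-7-yl 2-hydroxy-2-methyl-4,6-dioxocyclohexane-1-carboxylate (aldol adduct, cyclohexane carbons unassigned, formed in the flask) | CC(=O)OC/C=C/C1=CC2=CC(=O)[C@@](C)(OC(=O)C3C(=O)CC(=O)CC3(C)O)CC2=CO1 | intermediate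
25 | (7S)-3-[(1E)-3-acetoxyprop-1-en-1-yl]-7-methyl-6-oxo-7,8-dihydro-6H-isochromen-7-yl 2,4-dihydroxy-6-methylbenzoate (CNP0115558.1) | CC(=O)OC/C=C/C1=CC2=CC(=O)[C@@](C)(OC(=O)c3c(C)cc(O)cc3O)CC2=CO1 | target

**Step count**

Total: 15 steps. Longest linear sequence: 11 steps (1, 2, 3, 4, 7, 8, 9, 10, 11, 14, 15). Steps 5–6 and 12–13 are two-step branches that join at steps 7 and 14.

**Steps most likely to fail**

1. Step 8 (the proposed new method). The Lewis acid may bind the vinylogous C6 carbonyl so firmly that C8a loses its enol ether character. Ring closure would then stall and the activated epoxide would be consumed by rearrangement or by opening with adventitious nucleophiles; attack through C4 or at C7 would be lesser leaks.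
Fallback, from 13 back to 14, with the C8–C8a bond made by a radical-type Heck closure instead of a polar epoxide opening. MgI2·OEt2 (toluene/Et2O, −40 °C) would open the chelated keto epoxide at its CH2 to give the iodohydrin tert-butyl (2E)-3-{(4E)-4-[(3R)-3-hydroxy-4-iodo-3-methyl-2-oxobutylidene]-4H-pyran-2-yl}prop-2-enoate F1. Et3SiOTf/2,6-lutidine (CH2Cl2, −78 °C) would cap the tertiary alcohol, so that base cannot re-close the epoxide, giving tert-butyl (2E)-3-{(4E)-4-[(3R)-4-iodo-3-methyl-2-oxo-3-(triethylsilyloxy)butylidene]-4H-pyran-2-yl}prop-2-enoate F2. A palladium-catalysed alkyl Heck cyclisation (Pd(PPh3)4, 1,2,2,6,6-pentamethylpiperidine, benzene, 110 °C) would follow: the neopentyl-type C8 radical, which has no β-hydrogen, adds to C8a in a 6-exo-trig closure and the C1 palladium species loses H8a. This would give tert-butyl (2E)-3-[(7S)-7-methyl-6-oxo-7-(triethylsilyloxy)-7,8-dihydro-6H-isochromen-3-yl]prop-2-enoate F3, and HF·pyridine (THF, 0 °C) would return 14.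

2. Step 14. Capture of the acylketene by the hindered tertiary α-ketol may be slow, so that ketene dimerisation or cycloaddition to the enol ether alkenes takes over. In the following step the β-keto ester carbon may also condense with the C6 carbonyl instead of the chain ketone.
Fallback, from 18 back to 25, with a preformed aromatic acyl donor instead of building the ring on the ester. Commercial orsellinic acid would be persilylated (t-BuMe2SiCl, imidazole, DMF) to tert-butyldimethylsilyl 2,4-bis(tert-butyldimethylsilyloxy)-6-methylbenzoate F4. (COCl)2 with catalytic DMF (CH2Cl2, 0 °C to rt) would convert the silyl ester directly into 2,4-bis(tert-butyldimethylsilyloxy)-6-methylbenzoyl chloride F5. Acylation of 18 (4-dimethylaminopyridine, Et3N, CH2Cl2, 40 °C) would give (7S)-3-[(1E)-3-acetoxyprop-1-en-1-yl]-7-methyl-6-oxo-7,8-dihydro-6H-isochromen-7-yl 2,4-bis(tert-butyldimethylsilyloxy)-6-methylbenzoate F6. HF·pyridine (THF, 0 °C) would then free the two phenols without touching the acetate and give 25.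

3. Step 7. The acyl-substituted thiocarbonyl ylide may close through oxygen to a 1,3-oxathiole instead of the thiirane, the carbenoid may dimerise while the thione slows the catalyst, and the epoxide may not survive prolonged heating.
Fallback, from 7 and 9 back to 13, by addition–elimination on a 4-alkylthiopyrylium salt, the classical route to 4-ylidene-4H-pyrans. Thione 7 would be S-methylated (MeOTf, CH2Cl2, 0 °C) to 2-[(1E)-3-tert-butoxy-3-oxoprop-1-en-1-yl]-4-(methylsulfanyl)pyrylium trifluoromethanesulfonate F7. Acid 9 would be converted through its mixed anhydride 10 with MeNH(OMe)·HCl/N-methylmorpholine into (2S)-N-methoxy-N,2-dimethyloxirane-2-carboxamide F8, and with MeMgBr (THF, −78 °C) into 1-[(2S)-2-methyloxiran-2-yl]ethan-1-one F9. The lithium enolate of F9 (LiN(SiMe3)2, THF, −78 °C) would add to C4 of F7 and expel methanethiol, giving 13.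

**Further compounds**

F1 | step 8 | tert-butyl (2E)-3-{(4E)-4-[(3R)-3-hydroxy-4-iodo-3-methyl-2-oxobutylidene]-4H-pyran-2-yl}prop-2-enoate | CC(C)(C)OC(=O)/C=C/C1=C/C(=C/C(=O)[C@@](C)(O)CI)C=CO1
F2 | step 8 | tert-butyl (2E)-3-{(4E)-4-[(3R)-4-iodo-3-methyl-2-oxo-3-(triethylsilyloxy)butylidene]-4H-pyran-2-yl}prop-2-enoate | CC(C)(C)OC(=O)/C=C/C1=C/C(=C/C(=O)[C@@](C)(O[Si](CC)(CC)CC)CI)C=CO1
F3 | step 8 | tert-butyl (2E)-3-[(7S)-7-methyl-6-oxo-7-(triethylsilyloxy)-7,8-dihydro-6H-isochromen-3-yl]prop-2-enoate | CC(C)(C)OC(=O)/C=C/C1=CC2=CC(=O)[C@@](C)(O[Si](CC)(CC)CC)CC2=CO1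
F4 | step 14 | tert-butyldimethylsilyl 2,4-bis(tert-butyldimethylsilyloxy)-6-methylbenzoate | Cc1cc(O[Si](C)(C)C(C)(C)C)cc(O[Si](C)(C)C(C)(C)C)c1C(=O)O[Si](C)(C)C(C)(C)C
F5 | step 14 | 2,4-bis(tert-butyldimethylsilyloxy)-6-methylbenzoyl chloride | Cc1cc(O[Si](C)(C)C(C)(C)C)cc(O[Si](C)(C)C(C)(C)C)c1C(Cl)=O
F6 | step 14 | (7S)-3-[(1E)-3-acetoxyprop-1-en-1-yl]-7-methyl-6-oxo-7,8-dihydro-6H-isochromen-7-yl 2,4-bis(tert-butyldimethylsilyloxy)-6-methylbenzoate | CC(=O)OC/C=C/C1=CC2=CC(=O)[C@@](C)(OC(=O)c3c(C)cc(O[Si](C)(C)C(C)(C)C)cc3O[Si](C)(C)C(C)(C)C)CC2=CO1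
F7 | step 7 | 2-[(1E)-3-tert-butoxy-3-oxoprop-1-en-1-yl]-4-(methylsulfanyl)pyrylium trifluoromethanesulfonate | CC(C)(C)OC(=O)/C=C/c1cc(SC)cc[o+]1.[O-]S(=O)(=O)C(F)(F)F
F8 | step 7 | (2S)-N-methoxy-N,2-dimethyloxirane-2-carboxamide | CON(C)C(=O)[C@]1(C)CO1
F9 | step 7 | 1-[(2S)-2-methyloxiran-2-yl]ethan-1-one | CC(=O)[C@]1(C)CO1
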